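**Strategy.** The cyclobutane (C1 carrying the methylene-bearing arm, C2 the 3-oxobutyl arm, C3 = CMe2, C4 = CH2) is cut across C1–C2 and C3–C4. The carbon that becomes C(=CH2) on C1 and the first CH2 on C2 are 1,4-related, so one oxygen can bridge them as a tetrahydrofuran fused to the four-membered ring. A copper(I)-templated [2+2] photocycloaddition of an (S)-allylic prenyl ether therefore builds both rings, both C–C bonds and both ring stereocentres at once. The precursor is the O-prenyl ether of (S)-6-silyloxyhex-1-en-3-ol. Ether cleavage at CH2–O, oxidation of the carbinol, epimerisation at C1, methylenation, acetonylation and esterification finish the synthesis.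

Key step: step 6

Assumption: salts that differ from a numbered alcohol only by a metal or ammonium counter-ion before aqueous quench are not counted as separate compounds; the cyclobutane numbering C1–C4 given above is used throughout.

Step 1
Reactants: 1 butane-1,4-diol
Product: 2 4-[(triisopropylsilyl)oxy]butan-1-ol
Conditions: TIPSCl (1.0 equiv), imidazole, 1 (4 equiv), THF/DMF, 0 °C → rt
Reagents that add atoms: chlorotriisopropylsilane, CC(C)[Si](Cl)(C(C)C)C(C)C
Why: Imidazole-promoted silyl ether formation on a symmetrical diol used in excess should give mainly the mono-ether, and the surplus diol is removed by aqueous washing; the triisopropylsilyl group is chosen because it has no chromophore at 254 nm and is the trialkylsilyl group most likely to survive the later boron bromide and strong-base steps.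

Step 2
Reactants: 2 4-[(triisopropylsilyl)oxy]butan-1-ol
Product: 3 4-[(triisopropylsilyl)oxy]butanal
Conditions: TEMPO (10 mol%), PhI(OAc)2 (1.1 equiv), CH2Cl2, rt
Reagents that add atoms: none
Why: TEMPO/iodine(III) oxoammonium oxidation converts the primary alcohol into the aldehyde without over-oxidation under anhydrous conditions and leaves the silyl ether untouched.

Step 3
Reactants: 3 4-[(triisopropylsilyl)oxy]butanal; 4 vinylmagnesium bromide
Product: 5 rac-6-[(triisopropylsilyl)oxy]hex-1-en-3-ol
Conditions: THF, −78 → 0 °C; then H2O/aq. NH4Cl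
Reagents that add atoms: none
Why: Grignard 1,2-addition of the vinyl nucleophile to an unhindered aliphatic aldehyde should give the secondary allylic alcohol as the racemate, since nothing in the substrate biases the carbonyl faces.

Step 4
Reactants: 5 rac-6-[(triisopropylsilyl)oxy]hex-1-en-3-ol
Product: 6 (3S)-6-[(triisopropylsilyl)oxy]hex-1-en-3-ol
Conditions: Ti(OiPr)4 (0.15 equiv), D-(−)-DIPT (0.2 equiv), t-BuOOH (0.6 equiv, isooctane), 4 Å MS, CH2Cl2, −20 °C
Reagents that add atoms: none
Why: Sharpless kinetic resolution: with D-(−)-diisopropyl tartrate the titanium–tartrate catalyst epoxidises the (R)-alcohol much faster (to the erythro epoxy alcohol), so running slightly past half conversion should leave the (S)-alcohol, whose stereocentre is selected and not created, in high enantiomeric purity after chromatography.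

Step 5
Reactants: 6 (3S)-6-[(triisopropylsilyl)oxy]hex-1-en-3-ol; 7 1-bromo-3-methylbut-2-ene
Product: 8 (S)-triisopropyl({4-[(3-methylbut-2-en-1-yl)oxy]hex-5-en-1-yl}oxy)silane
Conditions: NaH, THF, 0 °C; 7, Bu4NI (cat.), 0 °C → rt
Reagents that add atoms: none
Why: Williamson ether synthesis: the sodium alkoxide displaces the primary allylic bromide by SN2 without touching the C–O stereocentre, and the hindered triisopropylsilyl group resists alkoxide-induced silyl migration.

Step 6
Reactants: 8 (S)-triisopropyl({4-[(3-methylbut-2-en-1-yl)oxy]hex-5-en-1-yl}oxy)silane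
Product: 9 (1R,2S,5R)-6,6-dimethyl-2-{3-[(triisopropylsilyl)oxy]propyl}-3-oxabicyclo[3.2.0]heptane
Conditions: (CuOTf)2·C6H6 (5 mol%), Et2O (degassed), hν 254 nm, quartz, rt
Reagents that add atoms: none
Why: Copper(I) binds both alkenes of the 1,6-diene as a bis(η2) chelate, and excitation of this complex joins the two internal alkene carbons and the two outer ones (CH2 with CMe2) suprafacially; the closest known reaction type is the Kochi–Salomon copper(I) triflate photobicyclisation of diallyl ethers to 3-oxabicyclo[3.2.0]heptanes. The tetrahydrofuran closes by bonding the internal vinyl carbon to the CH of the prenyl group across the three-atom C–O–C tether (five-membered, parallel rather than crossed closure), and the cyclobutane closes by the second bond between the terminal CH2 and CMe2, so the ring fusion can only be cis. The two new stereocentres (C1 and C5 of the bicycle) are fixed relative to each other by the cis fusion, and relative to the existing (S)-carbinol centre by the side chain taking the exo (convex) position away from the forming cyclobutane, which should give 1R,5R. The step needs this exo facial selectivity, which the allylic stereocentre sitting directly on the tether is expected to secure, and chemoselectivity, which is secured because the molecule holds no other alkene or chromophore and the bulky silyl ether does not compete for copper. Any endo diastereomer must be removed by chromatography here, because it would lead to the enantiomeric ketone once the carbinol is oxidised.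

Step 7
Reactants: 9 (1R,2S,5R)-6,6-dimethyl-2-{3-[(triisopropylsilyl)oxy]propyl}-3-oxabicyclo[3.2.0]heptane
Product: 11 (1S)-1-[(1R,2R)-2-(bromomethyl)-3,3-dimethylcyclobutyl]-4-[(triisopropylsilyl)oxy]butan-1-ol, via bromo dimethylborinate ester 10 (not isolated)
Conditions: Me2BBr (2 equiv), Et3N (0.2 equiv), CH2Cl2, 0 °C → rt; sat. aq. NaHCO3; crude 11 used at once
Reagents that add atoms: bromodimethylborane, CB(C)Br
Why: Guindon-type cleavage of a cyclic ether with a dialkylboron bromide: boron activates the ring oxygen and bromide opens the oxonium by SN2 at the primary CH2–O carbon in preference to the secondary carbinol carbon, so all three stereocentres are retained, the O–B bond is hydrolysed on work-up, and the hindered, weakly basic silyl ether oxygen should be left alone.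

Step 8
Reactants: 11 (1S)-1-[(1R,2R)-2-(bromomethyl)-3,3-dimethylcyclobutyl]-4-[(triisopropylsilyl)oxy]butan-1-ol
Product: 12 1-[(1R,2R)-2-(bromomethyl)-3,3-dimethylcyclobutyl]-4-[(triisopropylsilyl)oxy]butan-1-one (cis)
Conditions: Dess–Martin periodinane (1.3 equiv), CH2Cl2, 0 °C → rt
Reagents that add atoms: none
Why: Dess–Martin oxidation turns the secondary alcohol into the ketone without base, which removes the hydroxyl group before it can re-close onto the bromide and does not disturb the cis ring stereocentres.

Step 9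
Reactants: 12 1-[(1R,2R)-2-(bromomethyl)-3,3-dimethylcyclobutyl]-4-[(triisopropylsilyl)oxy]butan-1-one (cis)
Product: 13 1-[(1S,2R)-2-(bromomethyl)-3,3-dimethylcyclobutyl]-4-[(triisopropylsilyl)oxy]butan-1-one (trans)
Conditions: p-TsOH·H2O (0.3 equiv), PhMe, 60 °C
Reagents that add atoms: none
Why: Acid-catalysed enolisation and reprotonation (thermodynamic epimerisation) should invert the only enolisable stereocentre, the ring carbon C1 carrying the acyl group, to the less strained trans-1,2 arrangement, while C2 has no acidifying group; an enol is used instead of an enolate because an enolate could alkylate intramolecularly on the γ-bromide.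

Step 10
Reactants: 13 1-[(1S,2R)-2-(bromomethyl)-3,3-dimethylcyclobutyl]-4-[(triisopropylsilyl)oxy]butan-1-one (trans)
Product: 14 ({4-[(1S,2R)-2-(bromomethyl)-3,3-dimethylcyclobutyl]pent-4-en-1-yl}oxy)triisopropylsilane
Conditions: Zn, CH2Br2, TiCl4, THF (reagent pre-formed at 0–5 °C); 13, CH2Cl2, 0 °C → rt
Reagents that add atoms: dibromomethane, BrCBr
Why: Takai–Lombardo methylenation with the Zn/CH2Br2/TiCl4 reagent is non-basic, so the ketone should become the 1,1-disubstituted alkene without re-equilibrating the adjacent trans stereocentre and without affecting the primary bromide or the silyl ether.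

Step 11
Reactants: 14 ({4-[(1S,2R)-2-(bromomethyl)-3,3-dimethylcyclobutyl]pent-4-en-1-yl}oxy)triisopropylsilane; 15 acetone N,N-dimethylhydrazone
Product: 17 4-[(1R,4S)-2,2-dimethyl-4-(5-{[triisopropylsilyl]oxy}pent-1-en-2-yl)cyclobutyl]butan-2-one, via alkylated dimethylhydrazone 16 (not isolated)
Conditions: 15, n-BuLi, THF, −78 → 0 °C; 14, DMPU, −78 °C → rt; then sat. aq. oxalic acid, Et2O, rt
Reagents that add atoms: water, O
Why: Corey–Enders hydrazone alkylation: the lithiated acetone dimethylhydrazone, a strongly nucleophilic aza-enolate, displaces the primary bromide by SN2 at an achiral CH2 carbon, and mild biphasic acid hydrolysis of the hydrazone then liberates the methyl ketone without isomerising the alkene or removing the silyl group.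

Step 12
Reactants: 17 4-[(1R,4S)-2,2-dimethyl-4-(5-{[triisopropylsilyl]oxy}pent-1-en-2-yl)cyclobutyl]butan-2-one
Product: 18 4-[(1R,4S)-4-(5-hydroxypent-1-en-2-yl)-2,2-dimethylcyclobutyl]butan-2-one
Conditions: Bu4NF (1.5 equiv), THF, 0 °C → rt
Reagents that add atoms: none
Why: Fluoride-mediated desilylation frees the primary alcohol, and neither ring stereocentre is α to a carbonyl group, so the mildly basic conditions cannot epimerise them.

Step 13
Reactants: 18 4-[(1R,4S)-4-(5-hydroxypent-1-en-2-yl)-2,2-dimethylcyclobutyl]butan-2-one; 19 linoleic acid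
Product: 20 4-[(1S,2R)-3,3-dimethyl-2-(3-oxobutyl)cyclobutyl]pent-4-en-1-yl (9Z,12Z)-octadeca-9,12-dienoate (IN0146)
Conditions: DCC (1.2 equiv), DMAP (cat.), CH2Cl2, 0 °C → rt
Reagents that add atoms: none
Why: Steglich esterification (carbodiimide activation with DMAP acyl transfer) acylates the primary alcohol under neutral conditions at or below room temperature, which should keep the skipped (9Z,12Z)-diene from isomerising and leave the ketone untouched.

**Compound list**

1 | butane-1,4-diol | OCCCCO | starting material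
2 | 4-[(triisopropylsilyl)oxy]butan-1-ol | CC(C)[Si](C(C)C)(C(C)C)OCCCCO | intermediate
3 | 4-[(triisopropylsilyl)oxy]butanal | CC(C)[Si](C(C)C)(C(C)C)OCCCC=O | intermediate
4 | vinylmagnesium bromide | C=C[Mg]Br | starting material
5 | rac-6-[(triisopropylsilyl)oxy]hex-1-en-3-ol | CC(C)[Si](C(C)C)(C(C)C)OCCCC(O)C=C | intermediate
6 | (3S)-6-[(triisopropylsilyl)oxy]hex-1-en-3-ol | CC(C)[Si](C(C)C)(C(C)C)OCCC[C@H](O)C=C | intermediate
7 | 1-bromo-3-methylbut-2-ene | CC(C)=CCBr | starting material
8 | (S)-triisopropyl({4-[(3-methylbut-2-en-1-yl)oxy]hex-5-en-1-yl}oxy)silane | CC(C)[Si](C(C)C)(C(C)C)OCCC[C@@H](C=C)OCC=C(C)C | intermediate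
9 | (1R,2S,5R)-6,6-dimethyl-2-{3-[(triisopropylsilyl)oxy]propyl}-3-oxabicyclo[3.2.0]heptane | CC(C)[Si](C(C)C)(C(C)C)OCCC[C@@H]1OC[C@H]2C(C)(C)C[C@@H]12 | intermediate
10 | O-dimethylboryl (dimethylborinate) ester of 11 | CC(C)[Si](C(C)C)(C(C)C)OCCC[C@H](OB(C)C)[C@@H]1CC(C)(C)[C@@H]1CBr | intermediate
11 | (1S)-1-[(1R,2R)-2-(bromomethyl)-3,3-dimethylcyclobutyl]-4-[(triisopropylsilyl)oxy]butan-1-ol | CC(C)[Si](C(C)C)(C(C)C)OCCC[C@H](O)[C@@H]1CC(C)(C)[C@@H]1CBr | intermediate
12 | 1-[(1R,2R)-2-(bromomethyl)-3,3-dimethylcyclobutyl]-4-[(triisopropylsilyl)oxy]butan-1-one (cis) | CC(C)[Si](C(C)C)(C(C)C)OCCCC(=O)[C@@H]1CC(C)(C)[C@@H]1CBr | intermediate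
13 | 1-[(1S,2R)-2-(bromomethyl)-3,3-dimethylcyclobutyl]-4-[(triisopropylsilyl)oxy]butan-1-one (trans) | CC(C)[Si](C(C)C)(C(C)C)OCCCC(=O)[C@H]1CC(C)(C)[C@@H]1CBr | intermediate
14 | ({4-[(1S,2R)-2-(bromomethyl)-3,3-dimethylcyclobutyl]pent-4-en-1-yl}oxy)triisopropylsilane | C=C(CCCO[Si](C(C)C)(C(C)C)C(C)C)[C@H]1CC(C)(C)[C@@H]1CBr | intermediate
15 | acetone N,N-dimethylhydrazone | CC(C)=NN(C)C | starting material
16 | N,N-dimethylhydrazone of 17 (C=N isomers) | C=C(CCCO[Si](C(C)C)(C(C)C)C(C)C)[C@H]1CC(C)(C)[C@@H]1CCC(C)=NN(C)C | intermediate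
17 | 4-[(1R,4S)-2,2-dimethyl-4-(5-{[triisopropylsilyl]oxy}pent-1-en-2-yl)cyclobutyl]butan-2-one | C=C(CCCO[Si](C(C)C)(C(C)C)C(C)C)[C@H]1CC(C)(C)[C@@H]1CCC(C)=O | intermediate
18 | 4-[(1R,4S)-4-(5-hydroxypent-1-en-2-yl)-2,2-dimethylcyclobutyl]butan-2-one | C=C(CCCO)[C@H]1CC(C)(C)[C@@H]1CCC(C)=O | intermediate
19 | linoleic acid | CCCCC/C=C\C/C=C\CCCCCCCC(=O)O | starting material
20 | 4-[(1S,2R)-3,3-dimethyl-2-(3-oxobutyl)cyclobutyl]pent-4-en-1-yl (9Z,12Z)-octadeca-9,12-dienoate | C=C(CCCOC(=O)CCCCCCC/C=C\C/C=C\CCCCC)[C@H]1CC(C)(C)[C@@H]1CCC(C)=O | target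

**Totals and risks**

Total step count: 13. Longest linear sequence: 13 steps (from butane-1,4-diol).

Steps most likely to fail:

1. Step 6 (photobicyclisation). The trisubstituted prenyl alkene may bind copper(I) too weakly, so that cycloaddition is slow and Lewis-acid ionisation of the doubly allylic ether takes over; or the side chain may discriminate poorly between exo and endo positions. The fallback sets out from 6 and comes back at 9, and replaces the copper template by a triplet enoate chromophore that is removed afterwards. Cross-metathesis of 6 with methyl acrylate (Hoveyda–Grubbs II) would give methyl (2E,4S)-4-hydroxy-7-[(triisopropylsilyl)oxy]hept-2-enoate F1. O-Prenylation with 7 under neutral conditions (Ag2O) would give methyl (2E,4S)-4-[(3-methylbut-2-en-1-yl)oxy]-7-[(triisopropylsilyl)oxy]hept-2-enoate F2. Acetone-sensitised irradiation (about 300 nm) should close the same two bonds stepwise, through a five-membered-ring 1,4-diradical, to methyl 6,6-dimethyl-2-{3-[(triisopropylsilyl)oxy]propyl}-3-oxabicyclo[3.2.0]heptane-7-carboxylate F3 (C7 epimers, other centres as in 9). Saponification (LiOH) would give the corresponding 7-carboxylic acid F4, and radical hydrodecarboxylation (acridinium photoredox catalyst, thiol hydrogen donor) would return 9.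

2. Step 7 (ether cleavage). Bromide may be delivered to the secondary carbon, the activated oxonium may ionise at the carbinol with cyclobutylcarbinyl rearrangement, or the boron halide may strip the silyl ether. The fallback sets out from 9 and comes back at 17; it unmasks the ring oxidatively and uses no halide.
   - RuCl3/NaIO4 oxidation of the unhindered O–CH2 should give 6,6-dimethyl-2-{3-[(triisopropylsilyl)oxy]propyl}-3-oxabicyclo[3.2.0]heptan-4-one F5.
   - Me(MeO)NH·HCl/Me3Al would open the lactone to the cis hydroxy Weinreb amide, 2-[(1S)-1-hydroxy-4-(triisopropylsilyloxy)butyl]-N-methoxy-N,4,4-trimethylcyclobutane-1-carboxamide F6.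
   - Dess–Martin oxidation would give the cis keto amide F7.
   - DBU would epimerise only the ketone α-centre to the trans keto amide F8; base is safe here because no halide is present.
   - Wittig methylenation (Ph3P=CH2) would give the trans methylene Weinreb amide F9.
   - DIBAL-H at −78 °C would give the aldehyde (1R,4S)-2,2-dimethyl-4-[5-(triisopropylsilyloxy)pent-1-en-2-yl]cyclobutane-1-carbaldehyde F10.
   - Wittig reaction with Ph3P=CHC(O)CH3 would give the (E)-enone F11.
   - Copper hydride conjugate reduction (Stryker's reagent) would return 17.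

3. Step 11 (hydrazone alkylation). SN2 displacement at the β-branched bromide next to the quaternary carbon may be slow, so that the aza-enolate acts as a base or decomposes. The fallback sets out from 14 and comes back at 17. Copper-catalysed coupling with allylmagnesium bromide (Li2CuCl4 cat., THF, −78 → 0 °C) would give ({4-[(1S,2R)-2-(but-3-en-1-yl)-3,3-dimethylcyclobutyl]pent-4-en-1-yl}oxy)triisopropylsilane F12. Tsuji–Wacker oxidation (PdCl2, CuCl, O2, DMF/H2O), which is selective for the monosubstituted alkene over the 1,1-disubstituted one, would then give 17.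

**Further compounds**

F1 | step 6 | methyl (2E,4S)-4-hydroxy-7-[(triisopropylsilyl)oxy]hept-2-enoate | CC(C)[Si](C(C)C)(C(C)C)OCCC[C@H](O)/C=C/C(=O)OC
F2 | step 6 | methyl (2E,4S)-4-[(3-methylbut-2-en-1-yl)oxy]-7-[(triisopropylsilyl)oxy]hept-2-enoate | CC(C)[Si](C(C)C)(C(C)C)OCCC[C@@H](/C=C/C(=O)OC)OCC=C(C)C
F3 | step 6 | methyl 6,6-dimethyl-2-{3-[(triisopropylsilyl)oxy]propyl}-3-oxabicyclo[3.2.0]heptane-7-carboxylate (C7 epimers, other centres as in 9) | CC(C)[Si](C(C)C)(C(C)C)OCCC[C@@H]1OC[C@H]2C(C)(C)C(C(=O)OC)[C@@H]12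
F4 | step 6 | 6,6-dimethyl-2-{3-[(triisopropylsilyl)oxy]propyl}-3-oxabicyclo[3.2.0]heptane-7-carboxylic acid (C7 epimers, other centres as in 9) | CC(C)[Si](C(C)C)(C(C)C)OCCC[C@@H]1OC[C@H]2C(C)(C)C(C(=O)O)[C@@H]12
F5 | step 7 | 6,6-dimethyl-2-{3-[(triisopropylsilyl)oxy]propyl}-3-oxabicyclo[3.2.0]heptan-4-one (centres as in 9) | CC(C)[Si](C(C)C)(C(C)C)OCCC[C@@H]1OC(=O)[C@H]2C(C)(C)C[C@@H]12
F6 | step 7 | cis-2-[(1S)-1-hydroxy-4-(triisopropylsilyloxy)butyl]-N-methoxy-N,4,4-trimethylcyclobutane-1-carboxamide | CC(C)[Si](C(C)C)(C(C)C)OCCC[C@H](O)[C@@H]1CC(C)(C)[C@@H]1C(=O)N(C)OC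
F7 | step 7 | cis-N-methoxy-N,4,4-trimethyl-2-[4-(triisopropylsilyloxy)butanoyl]cyclobutane-1-carboxamide | CC(C)[Si](C(C)C)(C(C)C)OCCCC(=O)[C@@H]1CC(C)(C)[C@@H]1C(=O)N(C)OC
F8 | step 7 | trans-N-methoxy-N,4,4-trimethyl-2-[4-(triisopropylsilyloxy)butanoyl]cyclobutane-1-carboxamide | CC(C)[Si](C(C)C)(C(C)C)OCCCC(=O)[C@H]1CC(C)(C)[C@@H]1C(=O)N(C)OC
F9 | step 7 | trans-N-methoxy-N,4,4-trimethyl-2-[5-(triisopropylsilyloxy)pent-1-en-2-yl]cyclobutane-1-carboxamide | C=C(CCCO[Si](C(C)C)(C(C)C)C(C)C)[C@H]1CC(C)(C)[C@@H]1C(=O)N(C)OC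
F10 | step 7 | (1R,4S)-2,2-dimethyl-4-[5-(triisopropylsilyloxy)pent-1-en-2-yl]cyclobutane-1-carbaldehyde | C=C(CCCO[Si](C(C)C)(C(C)C)C(C)C)[C@H]1CC(C)(C)[C@@H]1C=O
F11 | step 7 | (3E)-4-{2,2-dimethyl-4-[5-(triisopropylsilyloxy)pent-1-en-2-yl]cyclobutyl}but-3-en-2-one (trans ring, centres as in 17) | C=C(CCCO[Si](C(C)C)(C(C)C)C(C)C)[C@H]1CC(C)(C)[C@@H]1/C=C/C(C)=O
F12 | step 11 | ({4-[(1S,2R)-2-(but-3-en-1-yl)-3,3-dimethylcyclobutyl]pent-4-en-1-yl}oxy)triisopropylsilane | C=C(CCCO[Si](C(C)C)(C(C)C)C(C)C)[C@H]1CC(C)(C)[C@@H]1CCC=C
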